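**Retrosynthetic overview**
1. Target 17 is an isobutyryl-filicinic-acid ring (six-membered carbocycle, gem-dimethyl at C5) fused to a 2,3-dihydrofuran. The O1–C7a bond is opened (cyclodehydration in the forward sense) and the two C5 methyl groups are removed (re-aromatisation), which leads to acylphloroglucinol diol 15.
2. Key disconnection: the bond between dihydrofuran C2 (the O1-bearing methine) and the exocyclic carbinol carbon C(OH)(CH3)(CH2CH2CH=CMe2). It is made by lithiation–borylation, 1,2-metallate rearrangement and C–B oxidation between the arene-bearing α-silyloxy boronic ester 7 and the tertiary carbenoid from benzoate 10.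
3. Enabling feature: these two atoms are adjacent oxygen-bearing sp3 carbons (ring C2–O1 next to the tertiary C–OH), that is, a masked 1,2-diol. The tertiary C–O bond can be read as an oxidised C–B bond, and the hydrogen analogue of that carbon is the secondary alcohol sulcatol, which is easy to obtain enantiopure.
4. Fragment 7 comes from 1 by C-allylation, MOM protection, Lemieux–Johnson cleavage and Cu-catalysed enantioselective aldehyde borylation. Fragment 10 comes from sulcatone by enzymatic reduction and Mitsunobu inversion. Each stereocentre is programmed on its own, so neither a methyl/homoprenyl face choice nor a site-selective diene oxidation is needed.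
5. Ring order: the carbocycle is present from 1 as the arene and is dearomatised in step 9. The dihydrofuran ring is closed last, in the same step.

Key step: step 7

Assumption: (S)-DTBM-SEGPHOS is taken as the ligand antipode that gives (R)-6 in step 4; the mirror-image ligand is used if the sense of induction is the reverse.
Assumption: the target is drawn as its exocyclic-enol tautomer; the 6-hydroxy-7-isobutyryl tautomer that forms on ring closure is the same compound.
Assumption: 1, 2, 8 and all reagents named are commercial.

Step 1
Reactants: 1 2-methyl-1-(2,4,6-trihydroxyphenyl)propan-1-one (phlorisobutyrophenone); 2 allyl bromide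
Product: 3 1-(3-allyl-2,4,6-trihydroxyphenyl)-2-methylpropan-1-one
Conditions: KOH (1 equiv), H2O, 0 °C → rt
Reagents that add atoms: none
Why: C-alkylation of the ambident acylphloroglucinol phenoxide in water, where the soft ring carbon should win over oxygen and the two free ring carbons are equivalent, so only one mono-C-allyl isomer is possible.

Step 2
Reactants: 3 1-(3-allyl-2,4,6-trihydroxyphenyl)-2-methylpropan-1-one
Product: 4 1-[3-allyl-2,4,6-tris(methoxymethoxy)phenyl]-2-methylpropan-1-one
Conditions: NaH, MOMCl, DMF, 0 °C → rt
Reagents that add atoms: chloromethyl methyl ether, COCCl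
Why: Williamson-type O-alkylation with a hard electrophile should cap all three phenols, the two chelated ones included, as base-stable acetals that also shield the aryl ketone.

Step 3
Reactants: 4 1-[3-allyl-2,4,6-tris(methoxymethoxy)phenyl]-2-methylpropan-1-one
Product: 5 2-[3-isobutyryl-2,4,6-tris(methoxymethoxy)phenyl]acetaldehyde
Conditions: OsO4 (cat.), NaIO4, 2,6-lutidine, dioxane/H2O, rt
Reagents that add atoms: sodium periodate, [Na+].[O-]I(=O)(=O)=O; osmium tetroxide (catalytic oxygen carrier), O=[Os](=O)(=O)=O
Why: Lemieux–Johnson oxidation should cleave the only alkene present, a monosubstituted one, and leave the electron-rich arene alone, which ozone might not.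

Step 4
Reactants: 5 2-[3-isobutyryl-2,4,6-tris(methoxymethoxy)phenyl]acetaldehyde
Product: 7 1-{3-[(2R)-2-(4,4,5,5-tetramethyl-1,3,2-dioxaborolan-2-yl)-2-(triethylsilyloxy)ethyl]-2,4,6-tris(methoxymethoxy)phenyl}-2-methylpropan-1-one, via α-hydroxy boronic ester 6 (not isolated)
Conditions: CuCl/(S)-DTBM-SEGPHOS (5 mol %), KOt-Bu (cat.), B2pin2, MeOH, THF, 30 °C; then TESCl, imidazole, CH2Cl2, 0 °C
Reagents that add atoms: bis(pinacolato)diboron, CC1(C)OB(OC1(C)C)B2OC(C)(C)C(C)(C)O2; chlorotriethylsilane, CC[Si](Cl)(CC)CC
Why: Copper(I)-catalysed enantioselective nucleophilic borylation of an aliphatic aldehyde, in which the chiral bisphosphine–boryl-copper adds to one C=O face and sets the (R) C–B/C–O centre, while the hindered aryl ketone is not attacked and immediate silylation blocks boron migration to oxygen.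

Step 5
Reactants: 8 6-methylhept-5-en-2-one (sulcatone)
Product: 9 (S)-6-methylhept-5-en-2-ol
Conditions: alcohol dehydrogenase from Thermoanaerobacter brockii, NADP+ (cat.), i-PrOH, Tris buffer pH 7.8, 37 °C
Reagents that add atoms: none
Why: Biocatalytic ketone reduction with Prelog selectivity, in which the enzyme pocket tells methyl from the long chain and sets the (S) carbinol centre.

Step 6
Reactants: 9 (S)-6-methylhept-5-en-2-ol
Product: 10 (R)-6-methylhept-5-en-2-yl 2,4,6-triisopropylbenzoate
Conditions: 2,4,6-triisopropylbenzoic acid, PPh3, DIAD, THF, 0 °C → rt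
Reagents that add atoms: 2,4,6-triisopropylbenzoic acid, CC(C)c1cc(C(C)C)c(C(=O)O)c(C(C)C)c1
Why: Mitsunobu esterification should proceed by SN2 with clean inversion to the (R)-benzoate, installing a group that is at once the director for lithiation, inert to organolithiums, and the later leaving group.

Step 7
Reactants: 10 (R)-6-methylhept-5-en-2-yl 2,4,6-triisopropylbenzoate; 7 (R)-α-triethylsilyloxy pinacol boronic ester
Product: 14 1-{3-[(2S,3R)-3-hydroxy-3,7-dimethyl-2-(triethylsilyloxy)oct-6-en-1-yl]-2,4,6-tris(methoxymethoxy)phenyl}-2-methylpropan-1-one, via lithiated benzoate 11 (not isolated), via lithium boronate complex 12 (not isolated), via tertiary boronic ester 13 (not isolated)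
Conditions: 10 (1.5 equiv), s-BuLi (1.4 equiv), TMEDA, CPME, −60 °C; 7 (1.0 equiv), −60 °C → 50 °C; then NaOH aq, H2O2, THF, 0 °C → rt
Reagents that add atoms: hydrogen peroxide, OO
Why: Proposed new method: s-BuLi/TMEDA, directed by the benzoate carbonyl, removes the carbinol proton of 10 with retention, the configurationally stable tertiary α-benzoyloxy organolithium 11 adds to the boron of 7 with retention to give 12, on warming the α-silyloxyalkyl carbon migrates from boron to the carbenoid carbon anti-periplanar to the departing triisopropylbenzoate (stereospecific 1,2-metallate rearrangement), and alkaline peroxide then replaces boron in 13 by hydroxyl with retention. The closest known reaction types are the lithiation–borylation of enantioenriched secondary dialkyl triisopropylbenzoates to tertiary boronic esters, the homologation of α-alkoxy boronic esters with halomethyl carbenoids, and the assembly of adjacent quaternary–tertiary carbons from tertiary benzylic carbenoids and secondary boronic esters; new here is the union of a non-benzylic tertiary carbenoid with a secondary α-oxygenated boronic ester, which delivers a differentiated 1,2-diol directly. No ring is closed in this step. The tertiary carbinol centre is controlled by the enzyme-set centre of 10 (retention, retention, inversion, retention, which gives R), and the secondary C–O centre is the catalyst-set centre of 7, which migrates with retention (S), so the methyl/homoprenyl face choice that defeats additions to the ketone never arises. The step needs attack at boron rather than at the aryl ketone, and forward migration rather than reversal or β-elimination; the ketone is flanked by two ortho-OMOM groups and an isopropyl group, s-BuLi is kept below the amount of 10 so that none is left over, the desired carbon is the only carbon ligand on boron that can migrate, and triethylsilyloxide is too poor a leaving group for the reverse migration or for elimination from 13.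

Step 8
Reactants: 14 (2S,3R)-tertiary alcohol with TES and three MOM groups
Product: 15 1-{3-[(2S,3R)-2,3-dihydroxy-3,7-dimethyloct-6-en-1-yl]-2,4,6-trihydroxyphenyl}-2-methylpropan-1-one
Conditions: HCl (cat.), MeOH, 40 °C
Reagents that add atoms: none
Why: Acid-catalysed transacetalisation of the aryl MOM ethers and solvolysis of the TES ether, under conditions that should neither ionise the non-allylic, non-benzylic tertiary alcohol nor protonate the trisubstituted alkene.

Step 9
Reactants: 15 1-{3-[(2S,3R)-2,3-dihydroxy-3,7-dimethyloct-6-en-1-yl]-2,4,6-trihydroxyphenyl}-2-methylpropan-1-one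
Product: 17 (2S)-6-hydroxy-2-[(2R)-2-hydroxy-6-methylhept-5-en-2-yl]-7-isobutyryl-5,5-dimethyl-2,3-dihydrobenzofuran-4(5H)-one (target CNP0317212.1), via dearomatised dienone diol 16 (not isolated)
Conditions: MeI (2.1 equiv), NaOMe, MeOH, 0 °C → rt; then AcOH to pH 4, PPTS (cat.), CH2Cl2, 4 Å MS, rt
Reagents that add atoms: iodomethane, CI
Why: Alkylative dearomatisation of an acylphloroglucinol, in which the polyphenoxide should be C-methylated twice at the only unsubstituted ring carbon (flanked by two oxyanions and less hindered than the side-chain-bearing carbon) to give 16, whose secondary hydroxyl then closes 5-exo-trig onto the free dienone carbonyl para to CMe2 and loses water (cyclodehydration of a 2-(2-hydroxyalkyl)-1,3-dione; closure at the enolised carbon next to CMe2 would be 5-endo-trig, and the tertiary hydroxyl is slower), with no bond to either stereocentre broken.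

**Compound list**
1 | 2-methyl-1-(2,4,6-trihydroxyphenyl)propan-1-one | CC(C)C(=O)c1c(O)cc(O)cc1O | starting material
2 | allyl bromide | C=CCBr | starting material
3 | 1-(3-allyl-2,4,6-trihydroxyphenyl)-2-methylpropan-1-one | CC(C)C(=O)c1c(O)cc(O)c(CC=C)c1O | intermediate
4 | 1-[3-allyl-2,4,6-tris(methoxymethoxy)phenyl]-2-methylpropan-1-one | CC(C)C(=O)c1c(OCOC)cc(OCOC)c(CC=C)c1OCOC | intermediate
5 | 2-[3-isobutyryl-2,4,6-tris(methoxymethoxy)phenyl]acetaldehyde | CC(C)C(=O)c1c(OCOC)cc(OCOC)c(CC=O)c1OCOC | intermediate
6 | (R)-α-hydroxy pinacol boronic ester | CC(C)C(=O)c1c(OCOC)cc(OCOC)c(C[C@H](O)B2OC(C)(C)C(C)(C)O2)c1OCOC | intermediate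
7 | (R)-α-triethylsilyloxy pinacol boronic ester | CC(C)C(=O)c1c(OCOC)cc(OCOC)c(C[C@H](O[Si](CC)(CC)CC)B2OC(C)(C)C(C)(C)O2)c1OCOC | intermediate
8 | 6-methylhept-5-en-2-one | CC(=O)CCC=C(C)C | starting material
9 | (S)-6-methylhept-5-en-2-ol | CC(C)=CCC[C@H](C)O | intermediate
10 | (R)-6-methylhept-5-en-2-yl 2,4,6-triisopropylbenzoate | CC(C)=CCC[C@@H](C)OC(=O)c1c(C(C)C)cc(C(C)C)cc1C(C)C | intermediate
11 | α-lithiated benzoate (Li in the place of H, retention) | CC(C)=CCC[C@@]([Li])(C)OC(=O)c1c(C(C)C)cc(C(C)C)cc1C(C)C | intermediate
12 | lithium boronate complex of 11 and 7 | [Li+].CC(C)=CCC[C@@](C)(OC(=O)c1c(C(C)C)cc(C(C)C)cc1C(C)C)[B-]2(OC(C)(C)C(C)(C)O2)[C@@H](O[Si](CC)(CC)CC)Cc3c(OCOC)cc(OCOC)c(C(=O)C(C)C)c3OCOC | intermediate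
13 | tertiary pinacol boronic ester (Bpin in the place of the OH of 14) | CC(C)=CCC[C@@](C)(B1OC(C)(C)C(C)(C)O1)[C@@H](O[Si](CC)(CC)CC)Cc2c(OCOC)cc(OCOC)c(C(=O)C(C)C)c2OCOC | intermediate
14 | (2S,3R)-tertiary alcohol, TES and tris-MOM protected | CC(C)=CCC[C@@](C)(O)[C@@H](O[Si](CC)(CC)CC)Cc1c(OCOC)cc(OCOC)c(C(=O)C(C)C)c1OCOC | intermediate
15 | (2S,3R)-diol of the free acylphloroglucinol | CC(C)=CCC[C@@](C)(O)[C@@H](O)Cc1c(O)cc(O)c(C(=O)C(C)C)c1O | intermediate
16 | 2-[(2S,3R)-2,3-dihydroxy-3,7-dimethyloct-6-en-1-yl]-3,5-dihydroxy-6-isobutyryl-4,4-dimethylcyclohexa-2,5-dien-1-one | CC(C)=CCC[C@@](C)(O)[C@@H](O)CC1=C(O)C(C)(C)C(O)=C(C(=O)C(C)C)C1=O | intermediate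
17 | CNP0317212.1 | CC(C)=CCC[C@@](C)(O)[C@@H]1CC2=C(O1)/C(=C(/O)C(C)C)C(=O)C(C)(C)C2=O | target

Total step count: 9. Longest linear sequence: 7 (steps 1–4 and 7–9).

**Steps most likely to fail**

Step 7. Boronate formation between two hindered partners may be slow or reversible, so that the carbenoid decomposes or loses configuration before migration; the migration itself may also be sluggish. The fallback uses known chemistry, sets out from 10 and 5, and comes back at 15. The same lithiated benzoate 11 is quenched directly with aldehyde 5. This is a carbonyl addition of a configurationally stable α-oxy organolithium with retention, and it gives the same sense at the tertiary carbon. The product is the hydroxy benzoate F1, a mixture at the new carbinol carbon. Dess–Martin oxidation would give the α-benzoyloxy ketone F2. Corey–Bakshi–Shibata reduction with the (R)-oxazaborolidine and catecholborane, with the tertiary carbon acting as the large group, should give the (S)-alcohol F3 under reagent control. LiAlH4 would remove the hindered benzoate and also reduce the aryl ketone, giving the triol F4. MnO2 should reoxidise only the benzylic alcohol to the keto diol F5, and acid methanolysis as in step 8 leads to 15.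

Step 9. Possible failures are over-alkylation at the ring carbon that bears the side chain, O-methylation, and ring closure through the tertiary hydroxyl, all on a late intermediate. The fallback sets out from 3 and comes back at 17; it moves the dearomatisation in front of the coupling. Compound 3 is methylated (MeI, NaOMe) to the 6-allyl isobutyrylfilicinic acid F6, where isomers can be removed on scale. MOMCl/i-Pr2NEt gives the bis(methoxymethyl) dienol ether F7, and Lemieux–Johnson cleavage gives the aldehyde F8. The conditions of step 4 give the α-silyloxy boronic ester F9, and the conditions of step 7 with 10 give the coupled tertiary alcohol F10. Mild acid (PPTS, MeOH, then CH2Cl2) removes both enol acetals and the silyl group, and the freed hydroxy dienone closes to 17.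

Step 4. Base-induced enolisation or self-condensation of the arylacetaldehyde may compete, and the two ortho substituents may lower the facial selectivity. The fallback sets out from 5 and comes back at 14; it replaces catalyst control by separation of diastereomers. An achiral N-heterocyclic-carbene copper catalyst with B2pin2/MeOH, followed by TESCl, gives the racemic α-silyloxy boronic ester F11. Coupling with enantiopure 10 under the conditions of step 7 is stereospecific for each antipode, so it should give 14 together with the (2R,3R)-epimer F12, which is removed by chromatography.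

**Further compounds**
F1 | step 7 | (3R)-hydroxy benzoate, both epimers at the secondary carbinol | CC(C)=CCC[C@@](C)(OC(=O)c1c(C(C)C)cc(C(C)C)cc1C(C)C)C(O)Cc2c(OCOC)cc(OCOC)c(C(=O)C(C)C)c2OCOC
F2 | step 7 | (R)-α-benzoyloxy ketone | CC(C)=CCC[C@@](C)(OC(=O)c1c(C(C)C)cc(C(C)C)cc1C(C)C)C(=O)Cc2c(OCOC)cc(OCOC)c(C(=O)C(C)C)c2OCOC
F3 | step 7 | (2S,3R)-hydroxy benzoate | CC(C)=CCC[C@@](C)(OC(=O)c1c(C(C)C)cc(C(C)C)cc1C(C)C)[C@@H](O)Cc2c(OCOC)cc(OCOC)c(C(=O)C(C)C)c2OCOC
F4 | step 7 | (2S,3R)-diol with the aryl ketone reduced to the benzylic alcohol | CC(C)=CCC[C@@](C)(O)[C@@H](O)Cc1c(OCOC)cc(OCOC)c(C(O)C(C)C)c1OCOC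
F5 | step 7 | (2S,3R)-keto diol, tris-MOM protected | CC(C)=CCC[C@@](C)(O)[C@@H](O)Cc1c(OCOC)cc(OCOC)c(C(=O)C(C)C)c1OCOC
F6 | step 9 | 6-allyl isobutyrylfilicinic acid | CC(C)C(=O)C1=C(O)C(C)(C)C(O)=C(CC=C)C1=O
F7 | step 9 | bis(methoxymethyl) dienol ether of F6 | CC(C)C(=O)C1=C(OCOC)C(C)(C)C(OCOC)=C(CC=C)C1=O
F8 | step 9 | dienone acetaldehyde | CC(C)C(=O)C1=C(OCOC)C(C)(C)C(OCOC)=C(CC=O)C1=O
F9 | step 9 | (R)-α-triethylsilyloxy pinacol boronic ester of the dienone | CC(C)C(=O)C1=C(OCOC)C(C)(C)C(OCOC)=C(C[C@H](O[Si](CC)(CC)CC)B2OC(C)(C)C(C)(C)O2)C1=O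
F10 | step 9 | (2S,3R)-coupled tertiary alcohol of the dienone | CC(C)=CCC[C@@](C)(O)[C@@H](O[Si](CC)(CC)CC)CC1=C(OCOC)C(C)(C)C(OCOC)=C(C(=O)C(C)C)C1=O
F11 | step 4 | racemic α-triethylsilyloxy pinacol boronic ester | CC(C)C(=O)c1c(OCOC)cc(OCOC)c(CC(O[Si](CC)(CC)CC)B2OC(C)(C)C(C)(C)O2)c1OCOC
F12 | step 4 | (2R,3R)-epimer of 14 | CC(C)=CCC[C@@](C)(O)[C@H](O[Si](CC)(CC)CC)Cc1c(OCOC)cc(OCOC)c(C(=O)C(C)C)c1OCOC
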